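**Retrosynthetic overview**

1. Numbering is that of eremophilane: ring A = C1–C5 + C10, ring B = C5–C10, isopropenyl on C7, β = face of the C5 methyl. The target comes from C9-selective acylation and C2 desilylation of a 7β-isopropenyl-8α,9α-diol, which comes from trans-diaxial opening of a 7α,8α-epoxy-9α-ol at C7 by an isopropenyl nucleophile.
2. The epoxy alcohol comes from a Δ7-en-9α-ol, this from a 9α-silyloxy-8-ketone, and this from a Δ9(10)-en-8-one. Dissolving-metal reduction sets C10 (trans fusion), Rubottom oxidation sets C9, and enol triflate reduction places the alkene at C7=C8.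
3. The Δ9(10)-en-8-one comes from (S)-carvone (ring A, purchased), a methyl group (onto C4) and a four-carbon silyl enone (C6–C9). A one-flask conjugate addition / Michael addition / aldol condensation forms C4–CH3, C5–C6 and C9=C10 and closes ring B. The carvone isopropenyl at C2 is afterwards degraded to the C2 oxygen with retention (Criegee rearrangement).
4. Enabling feature: ring-fusion carbon C10 is flanked in ring A by the methylated quaternary C5 and, one bond further, by the methylated C4, and it stands 1,5 to the oxygenated C8 of ring B (C10–C5–C6–C7–C8). With C10 as a carbonyl this is the retron of 1,4-methyl addition to a 2-methylcyclohex-2-enone, α-alkylation at C5 and aldol closure of C9 onto C10; C2 carries oxygen exactly where carvone carries its stereocontrolling isopropenyl group.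
5. Ring order: ring A (chiral pool) first, ring B last (step 1); the later epoxide is only a temporary ring.

Key step: step 1

Remark: compounds 2 and 20 are taken as catalogue reagents; all bicyclic intermediates are named with the numbering and α/β convention given above.

**Route**

Step 1
Reactants: 1 (S)-(+)-carvone; 2 trimethyl(3-oxobut-1-en-2-yl)silane
Product: 5 octalone (2α-isopropenyl-4β,5β-dimethyl-Δ9(10)-octalin-8-one), via lithium enolate 3 (not isolated), via silyl diketone 4 (not isolated)
Conditions: MeLi, CuI, Et2O, 0 °C; 1, −78 → 0 °C; 2, −78 °C → rt; then NaOMe, MeOH, rt → 60 °C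
Reagents that add atoms: lithium dimethylcuprate, [Li+].C[Cu-]C (made in the flask from methyllithium, C[Li], and CuI)
Why: Me2CuLi adds 1,4 to the enone of 1 by axial attack anti to the C2 isopropenyl group (trans-3,5 relationship), which sets C4 and gives the regiodefined enolate 3; 3 then adds in a Michael reaction through C5 to the silyl enone 2 on the face anti to the new C4 methyl, which sets the quaternary C5 with the two methyls cis, the silyl group stabilising the new enolate and suppressing polymerisation of the acceptor. Methoxide then removes the silyl group from 4, and the methyl ketone enolate (C9) closes ring B on the C10 carbonyl by a 6-(enolexo)-exo-trig aldol addition followed by E1cB dehydration to the conjugated enone. The closest known reaction type is the conjugate addition–Robinson annulation with an α-silyl vinyl ketone as Michael acceptor. C2 comes unchanged from carvone, C4 is controlled by C2, and C5 is controlled by C4. The step needs regiocontrol of the enolate (C5, not C1), which the conjugate addition itself secures, and regiocontrol of the aldol (ring B, not a bridged ketol from C1 attacking C8), which is secured because only the ring B ketol can dehydrate while the bridged one reverts.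

Step 2
Reactants: 5 octalone (2α-isopropenyl-4β,5β-dimethyl-Δ9(10)-octalin-8-one)
Product: 7 acetate (2α-acetoxy-4β,5β-dimethyl-Δ9(10)-octalin-8-one), via methoxy hydroperoxide 6 (not isolated)
Conditions: O3 (1 equiv, indicator-controlled), CH2Cl2–MeOH, −78 °C; then Ac2O, Et3N, DMAP (cat.), −78 → 40 °C
Reagents that add atoms: ozone, [O-][O+]=O; methanol, CO
Why: ozone should cleave only the electron-rich 1,1-disubstituted alkene (the enone C9=C10 is deactivated), and acetylation of the methoxy hydroperoxide 6 triggers a Criegee rearrangement in which C2 migrates from carbon to oxygen with retention, so the 2α configuration is kept and the acetyl group of 7 is the former C(CH3) of the isopropenyl group.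

Step 3
Reactants: 7 acetate (2α-acetoxy-4β,5β-dimethyl-Δ9(10)-octalin-8-one)
Product: 8 alcohol (2α-hydroxy-4β,5β-dimethyl-Δ9(10)-octalin-8-one)
Conditions: K2CO3 (cat.), MeOH, 0 °C
Reagents that add atoms: none
Why: base-catalysed transesterification with methanol at low temperature should free the C2 hydroxyl without touching the enone or any stereocenter.

Step 4
Reactants: 8 alcohol (2α-hydroxy-4β,5β-dimethyl-Δ9(10)-octalin-8-one)
Product: 9 silyl ether (2α-(tert-butyldimethylsilyloxy)-4β,5β-dimethyl-Δ9(10)-octalin-8-one)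
Conditions: t-BuMe2SiCl, imidazole, DMF, rt
Reagents that add atoms: tert-butyldimethylsilyl chloride, CC(C)(C)[Si](C)(C)Cl
Why: standard silyl ether protection of a secondary alcohol masks the C2 hydroxyl through the reductive, basic and organometallic steps that follow.

Step 5
Reactants: 9 silyl ether (2α-(tert-butyldimethylsilyloxy)-4β,5β-dimethyl-Δ9(10)-octalin-8-one)
Product: 11 silyl enol ether (2α-(tert-butyldimethylsilyloxy)-8-(triethylsilyloxy)-4β,5β-dimethyl-10α-H-Δ8(9)-octalin), via lithium enolate 10 (not isolated)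
Conditions: Li, NH3 (l)–THF, t-BuOH (1 equiv), −78 °C; isoprene; NH3 off; then Et3SiCl, Et3N, THF, −78 → 0 °C
Reagents that add atoms: chlorotriethylsilane, CC[Si](Cl)(CC)CC
Why: Birch-type dissolving-metal reduction of the enone protonates the β-carbon C10 axially, anti to the C5 methyl, which should give the trans ring fusion (10α-H), and the regiodefined C8–C9 lithium enolate 10 is trapped on oxygen before it can equilibrate.

Step 6
Reactants: 11 silyl enol ether (2α-(tert-butyldimethylsilyloxy)-8-(triethylsilyloxy)-4β,5β-dimethyl-10α-H-Δ8(9)-octalin)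
Product: 13 silyloxy ketone (2α-(tert-butyldimethylsilyloxy)-9α-(triethylsilyloxy)-4β,5β-dimethyl-10α-H-decalin-8-one), via siloxy epoxide 12 (not isolated)
Conditions: mCPBA, NaHCO3, CH2Cl2, −20 → 0 °C
Reagents that add atoms: 3-chloroperbenzoic acid, OOC(=O)c1cccc(Cl)c1
Why: in this Rubottom oxidation the peracid should attack C8=C9 from the α face because the axial C5 methyl (1,3 to C9) shields the β face, and the siloxy epoxide 12 opens with 1,4-silyl migration to the equatorial 9α-silyloxy ketone.

Step 7
Reactants: 13 silyloxy ketone (2α-(tert-butyldimethylsilyloxy)-9α-(triethylsilyloxy)-4β,5β-dimethyl-10α-H-decalin-8-one)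
Product: 15 enol triflate (2α-(tert-butyldimethylsilyloxy)-9α-(triethylsilyloxy)-4β,5β-dimethyl-10α-H-Δ7-octalin-8-yl trifluoromethanesulfonate), via potassium enolate 14 (not isolated)
Conditions: KN(SiMe3)2, THF, −78 °C; then PhNTf2, −78 → 0 °C
Reagents that add atoms: N-phenylbis(trifluoromethanesulfonimide), O=S(=O)(N(c1ccccc1)S(=O)(=O)C(F)(F)F)C(F)(F)F
Why: kinetic deprotonation with a bulky amide base should occur at the unhindered C7 methylene and not at the silyloxy-bearing C9, and O-sulfonylation of the enolate 14 fixes the C7=C8 enol triflate.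

Step 8
Reactants: 15 enol triflate (2α-(tert-butyldimethylsilyloxy)-9α-(triethylsilyloxy)-4β,5β-dimethyl-10α-H-Δ7-octalin-8-yl trifluoromethanesulfonate)
Product: 16 alkene (2α-(tert-butyldimethylsilyloxy)-9α-(triethylsilyloxy)-4β,5β-dimethyl-10α-H-Δ7-octalin)
Conditions: Pd(OAc)2 (cat.), PPh3, n-Bu3N, HCO2H, DMF, 60 °C
Reagents that add atoms: none
Why: palladium-catalysed formate reduction of an enol triflate (oxidative addition, formate exchange, decarboxylation, reductive elimination) replaces the triflate by hydrogen without moving the double bond or touching the silyl ethers.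

Step 9
Reactants: 16 alkene (2α-(tert-butyldimethylsilyloxy)-9α-(triethylsilyloxy)-4β,5β-dimethyl-10α-H-Δ7-octalin)
Product: 17 allylic alcohol (2α-(tert-butyldimethylsilyloxy)-4β,5β-dimethyl-10α-H-Δ7-octalin-9α-ol)
Conditions: PPTS (cat.), MeOH, 0 °C → rt
Reagents that add atoms: none
Why: acid-catalysed methanolysis cleaves a triethylsilyl ether far faster than a secondary tert-butyldimethylsilyl ether, so only the allylic C9 hydroxyl should be released.

Step 10
Reactants: 17 allylic alcohol (2α-(tert-butyldimethylsilyloxy)-4β,5β-dimethyl-10α-H-Δ7-octalin-9α-ol)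
Product: 18 epoxy alcohol (7α,8α-epoxy-2α-(tert-butyldimethylsilyloxy)-4β,5β-dimethyl-10α-H-decalin-9α-ol)
Conditions: mCPBA, NaHCO3, CH2Cl2, 0 °C
Reagents that add atoms: 3-chloroperbenzoic acid, OOC(=O)c1cccc(Cl)c1
Why: hydroxyl-directed (Henbest) peracid epoxidation delivers oxygen syn to the 9α-hydroxyl, and this α face is also the one not shielded by the axial C5 methyl, so the 7α,8α-epoxide should form.

Step 11
Reactants: 18 epoxy alcohol (7α,8α-epoxy-2α-(tert-butyldimethylsilyloxy)-4β,5β-dimethyl-10α-H-decalin-9α-ol)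
Product: 19 diol (2α-(tert-butyldimethylsilyloxy)-7β-isopropenyl-4β,5β-dimethyl-10α-H-decalin-8α,9α-diol)
Conditions: CH2=C(CH3)MgBr (3 equiv), CuI (10 mol %), THF, −30 → 0 °C; aq. NH4Cl
Reagents that add atoms: isopropenylmagnesium bromide, CC(=C)[Mg]Br
Why: copper-catalysed Grignard opening of a cyclohexene oxide follows the Fürst–Plattner rule, so attack at C7 from the β face should give the chair-like trans-diaxial product (7β-isopropenyl, 8α-OH) and set C7 and C8, while attack at C8 is disfavoured by the twist-boat it requires and by the adjacent C9 oxygen.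

Step 12
Reactants: 19 diol (2α-(tert-butyldimethylsilyloxy)-7β-isopropenyl-4β,5β-dimethyl-10α-H-decalin-8α,9α-diol); 20 (E)-3-methylpent-2-enoic acid
Product: 21 ester (2α-(tert-butyldimethylsilyloxy)-8α-hydroxy-7β-isopropenyl-4β,5β-dimethyl-10α-H-decalin-9α-yl (E)-3-methylpent-2-enoate)
Conditions: DCC, DMAP (10 mol %), CH2Cl2, 0 °C → rt
Reagents that add atoms: none
Why: in this Steglich esterification the equatorial 9α-hydroxyl should react in preference to the axial 8α-hydroxyl, which is flanked by the axial isopropenyl group and two 1,3-diaxial hydrogens, and the low DMAP loading at 0 °C should preserve the E-enoate.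

Step 13
Reactants: 21 ester (2α-(tert-butyldimethylsilyloxy)-8α-hydroxy-7β-isopropenyl-4β,5β-dimethyl-10α-H-decalin-9α-yl (E)-3-methylpent-2-enoate)
Product: 22 target CNP0129603.2 (2α,8α-dihydroxy-7β-isopropenyl-4β,5β-dimethyl-10α-H-decalin-9α-yl (E)-3-methylpent-2-enoate)
Conditions: HF·pyridine, pyridine, THF, 0 °C → rt
Reagents that add atoms: none
Why: buffered fluoride-mediated desilylation under mildly acidic conditions should remove the secondary silyl ether without migrating the C9 ester to the cis C8 hydroxyl, protonating the isopropenyl group or touching any stereocenter.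

**Compound list**

1 | (S)-(+)-carvone, (5S)-2-methyl-5-(prop-1-en-2-yl)cyclohex-2-en-1-one | CC1=CC[C@H](C(C)=C)CC1=O | starting material
2 | trimethyl(3-oxobut-1-en-2-yl)silane, 3-(trimethylsilyl)but-3-en-2-one | CC(=O)C(=C)[Si](C)(C)C | starting material
3 | lithium (3S,5S)-2,3-dimethyl-5-(prop-1-en-2-yl)cyclohex-1-en-1-olate (ring A enolate O–C10=C5, 4β-methyl, 2α-isopropenyl; not isolated) | [Li]OC1=C(C)[C@@H](C)C[C@H](C(C)=C)C1 | intermediate
4 | (2R,3S,5S)-2,3-dimethyl-2-[3-oxo-2-(trimethylsilyl)butyl]-5-(prop-1-en-2-yl)cyclohexan-1-one (mixture at the silyl-bearing carbon; not isolated) | CC(=O)C([Si](C)(C)C)C[C@]1(C)[C@@H](C)C[C@H](C(C)=C)CC1=O | intermediate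
5 | 2α-isopropenyl-4β,5β-dimethyl-Δ9(10)-octalin-8-one | O=C1CC[C@]2(C)[C@@H](C)C[C@H](C(C)=C)CC2=C1 | intermediate
6 | 2α-(2-hydroperoxy-2-methoxyprop-2-yl)-4β,5β-dimethyl-Δ9(10)-octalin-8-one (mixture at the peroxy carbon; not isolated) | O=C1CC[C@]2(C)[C@@H](C)C[C@H](C(C)(OC)OO)CC2=C1 | intermediate
7 | 2α-acetoxy-4β,5β-dimethyl-Δ9(10)-octalin-8-one | O=C1CC[C@]2(C)[C@@H](C)C[C@H](OC(C)=O)CC2=C1 | intermediate
8 | 2α-hydroxy-4β,5β-dimethyl-Δ9(10)-octalin-8-one | O=C1CC[C@]2(C)[C@@H](C)C[C@H](O)CC2=C1 | intermediate
9 | 2α-(tert-butyldimethylsilyloxy)-4β,5β-dimethyl-Δ9(10)-octalin-8-one | O=C1CC[C@]2(C)[C@@H](C)C[C@H](O[Si](C)(C)C(C)(C)C)CC2=C1 | intermediate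
10 | lithium 2α-(tert-butyldimethylsilyloxy)-4β,5β-dimethyl-10α-H-Δ8(9)-octalin-8-olate (not isolated) | [Li]OC=1CC[C@]2(C)[C@@H](C)C[C@H](O[Si](C)(C)C(C)(C)C)C[C@H]2C=1 | intermediate
11 | 2α-(tert-butyldimethylsilyloxy)-8-(triethylsilyloxy)-4β,5β-dimethyl-10α-H-Δ8(9)-octalin | CC[Si](CC)(CC)OC=1CC[C@]2(C)[C@@H](C)C[C@H](O[Si](C)(C)C(C)(C)C)C[C@H]2C=1 | intermediate
12 | 8α,9α-epoxy-2α-(tert-butyldimethylsilyloxy)-8β-(triethylsilyloxy)-4β,5β-dimethyl-10α-H-decalin (not isolated) | CC[Si](CC)(CC)O[C@@]12CC[C@]3(C)[C@@H](C)C[C@H](O[Si](C)(C)C(C)(C)C)C[C@H]3[C@@H]1O2 | intermediate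
13 | 2α-(tert-butyldimethylsilyloxy)-9α-(triethylsilyloxy)-4β,5β-dimethyl-10α-H-decalin-8-one | O=C1CC[C@]2(C)[C@@H](C)C[C@H](O[Si](C)(C)C(C)(C)C)C[C@H]2[C@@H]1O[Si](CC)(CC)CC | intermediate
14 | potassium 2α-(tert-butyldimethylsilyloxy)-9α-(triethylsilyloxy)-4β,5β-dimethyl-10α-H-Δ7-octalin-8-olate (not isolated) | [K]OC1=CC[C@]2(C)[C@@H](C)C[C@H](O[Si](C)(C)C(C)(C)C)C[C@H]2[C@@H]1O[Si](CC)(CC)CC | intermediate
15 | 2α-(tert-butyldimethylsilyloxy)-9α-(triethylsilyloxy)-4β,5β-dimethyl-10α-H-Δ7-octalin-8-yl trifluoromethanesulfonate | O=S(=O)(OC1=CC[C@]2(C)[C@@H](C)C[C@H](O[Si](C)(C)C(C)(C)C)C[C@H]2[C@@H]1O[Si](CC)(CC)CC)C(F)(F)F | intermediate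
16 | 2α-(tert-butyldimethylsilyloxy)-9α-(triethylsilyloxy)-4β,5β-dimethyl-10α-H-Δ7-octalin | C1=CC[C@]2(C)[C@@H](C)C[C@H](O[Si](C)(C)C(C)(C)C)C[C@H]2[C@@H]1O[Si](CC)(CC)CC | intermediate
17 | 2α-(tert-butyldimethylsilyloxy)-4β,5β-dimethyl-10α-H-Δ7-octalin-9α-ol | C1=CC[C@]2(C)[C@@H](C)C[C@H](O[Si](C)(C)C(C)(C)C)C[C@H]2[C@@H]1O | intermediate
18 | 7α,8α-epoxy-2α-(tert-butyldimethylsilyloxy)-4β,5β-dimethyl-10α-H-decalin-9α-ol | O1[C@@H]2C[C@]3(C)[C@@H](C)C[C@H](O[Si](C)(C)C(C)(C)C)C[C@H]3[C@H](O)[C@H]12 | intermediate
19 | 2α-(tert-butyldimethylsilyloxy)-7β-isopropenyl-4β,5β-dimethyl-10α-H-decalin-8α,9α-diol | C=C(C)[C@H]1C[C@]2(C)[C@@H](C)C[C@H](O[Si](C)(C)C(C)(C)C)C[C@H]2[C@H](O)[C@@H]1O | intermediate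
20 | (E)-3-methylpent-2-enoic acid | OC(=O)/C=C(\C)CC | starting material
21 | 2α-(tert-butyldimethylsilyloxy)-8α-hydroxy-7β-isopropenyl-4β,5β-dimethyl-10α-H-decalin-9α-yl (E)-3-methylpent-2-enoate | C=C(C)[C@H]1C[C@]2(C)[C@@H](C)C[C@H](O[Si](C)(C)C(C)(C)C)C[C@H]2[C@H](OC(=O)/C=C(\C)CC)[C@@H]1O | intermediate
22 | CNP0129603.2, (2S,4S,5R,7R,8R,9S,10R)-2α,8α-dihydroxy-7β-isopropenyl-4β,5β-dimethyl-10α-H-decalin-9α-yl (E)-3-methylpent-2-enoate (eremophilane numbering) | C=C(C)[C@H]1C[C@]2(C)[C@@H](C)C[C@H](O)C[C@H]2[C@H](OC(=O)/C=C(\C)CC)[C@@H]1O | target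

**Step count and risks**

Total steps: 13. Longest linear sequence: 13 steps (from 1).

Steps most likely to fail:

Step 11. The axial approach to C7 is 1,3-related to the C5 methyl, so the copper reagent may open the epoxide only slowly, and the magnesium salts may instead cause halohydrin formation or rearrangement of the epoxide to a ketone. The fallback sets out from 18 and uses a slim sp-hybridised nucleophile: LiC≡CH·H2NCH2CH2NH2 in DMSO should open the epoxide trans-diaxially to the 7β-ethynyl-8α,9α-diol F1. The alkyne is then turned into the isopropenyl group by zirconium-catalysed carboalumination (Me3Al in excess, Cp2ZrCl2, CH2Cl2, then aqueous quench), which places CH3 on the inner and H on the terminal alkyne carbon; this comes back to the route at 19.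

Step 12. The two hydroxyls of the cis-diol may not be discriminated well enough, the acyl group may migrate between them, and the activated acid may lose its E geometry or deconjugate. The fallback sets out from 19: heating with Bu2SnO in toluene with removal of water should give the dibutylstannylene acetal F2, which is treated without amine base with (E)-3-methylpent-2-enoyl chloride F3 (made from 20 with oxalyl chloride and catalytic DMF). Stannylene acetals of cis-diols are acylated at the equatorial oxygen, here O9, so this comes back to the route at 21.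

Step 1. The hindered copper-containing enolate 3 may transfer a proton to the enone 2 or polymerise it instead of adding, or the facial selectivity at C5 may be poor. The fallback sets out from 1 with the same cuprate addition, but enolate 3 is alkylated with allyl bromide (THF, HMPA) to the 2-allyl ketone F4. Wacker oxidation (PdCl2, CuCl, O2, DMF–H2O), which should convert the monosubstituted alkene and leave the 1,1-disubstituted isopropenyl group, gives the 1,5-diketone F5, and NaOMe in MeOH closes ring B by aldol condensation; this comes back to the route at 5.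

**Further compounds**

F1 | step 11 | 2α-(tert-butyldimethylsilyloxy)-7β-ethynyl-4β,5β-dimethyl-10α-H-decalin-8α,9α-diol | C#C[C@H]1C[C@]2(C)[C@@H](C)C[C@H](O[Si](C)(C)C(C)(C)C)C[C@H]2[C@H](O)[C@@H]1O
F2 | step 12 | 8α,9α-O-dibutylstannylene acetal of 19 | C=C(C)[C@H]1C[C@]2(C)[C@@H](C)C[C@H](O[Si](C)(C)C(C)(C)C)C[C@H]2[C@@H]3O[Sn](CCCC)(CCCC)O[C@H]13
F3 | step 12 | (E)-3-methylpent-2-enoyl chloride | ClC(=O)/C=C(\C)CC
F4 | step 1 | (2R,3S,5S)-2,3-dimethyl-2-(prop-2-en-1-yl)-5-(prop-1-en-2-yl)cyclohexan-1-one | C=CC[C@]1(C)[C@@H](C)C[C@H](C(C)=C)CC1=O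
F5 | step 1 | (2R,3S,5S)-2,3-dimethyl-2-(3-oxobutyl)-5-(prop-1-en-2-yl)cyclohexan-1-one | CC(=O)CC[C@]1(C)[C@@H](C)C[C@H](C(C)=C)CC1=O
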